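**Plan**

1. Locants: flavonol unit unprimed/′, flavone unit ″/‴. Retrosynthetic cuts, in order: the flavonol C ring at O1–C2 and C3–O (Algar–Flynn–Oyamada), then Cα=Cβ of the chalcone and the ring-A–acetyl bond; the flavone C ring at O1″–C2″ and C2″–C3″ (Claisen); last the interflavonoid bond C6–C3‴, cut between two C–H carbons.
2. Forward: C6–C3‴ is made first, from methyl 4-hydroxybenzoate and 1,3-diisopropoxybenzene, by anodic dehydrogenative cross-coupling. The flavone pyranone is then built on the ester end (step 3), the flavonol pyranone on the resorcinol end (steps 4–5), and O7 is unmasked (step 6).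
3. Enabling feature: C6 of ring A is ortho to O7 and para to O1; C3‴ of ring B is ortho to O4‴, and its para carbon C1‴ already bears the future C2″. Both are the innate oxidative-coupling sites of a resorcinol diether and of a para-blocked phenol, and both partners are symmetric, so only one cross-coupled constitution can form.
4. The two isopropyl ethers make the resorcinol ring nucleophilic in step 1; one is lost under chelation control to free O1 in step 4; the other protects O7 to the end.
5. Stereochemistry: the target has no stereocentre and no stable axis, so nothing has to be set.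

Key step: step 1

Assumption: the C6–C3‴ axis carries only two ortho substituents (7-OH, 4‴-OMe) and is not configurationally stable, so the "single enantiomer" is the achiral compound itself.

**Route**

Step 1
Reactants: 1 methyl 4-hydroxybenzoate; 2 1,3-di(propan-2-yloxy)benzene
Product: 3 methyl 4-hydroxy-3-[2,4-di(propan-2-yloxy)phenyl]benzoate
Conditions: undivided cell, BDD anode, Pt cathode, constant current (5 mA cm⁻², ca. 2.2 F per mol of 1); 2 (3 equiv), iPr2NEt (1 equiv), HFIP, 30 °C
Reagents that add atoms: none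
Why: Anodic dehydrogenative phenol–arene cross-coupling: in HFIP the amine turns 1 into its hydrogen-bonded phenolate, which is oxidised at the BDD anode below the potential of HFIP-solvated 2 to an electrophilic, ester-substituted phenoxyl radical; this radical is trapped at an ortho carbon by C4 of the nucleophilic arene 2 (present in excess), and a second electron transfer with loss of two protons rearomatises both rings while protons are reduced to H2 at the cathode. The closest known reaction types are the anodic phenol–arene C–C cross-coupling in HFIP on boron-doped diamond and the base-assisted anodic C–C coupling of phenols that carry electron-withdrawing groups. No ring is closed and no stereocentre is formed; the new C–C bond is the future C6–C3‴ bond. The step needs cross- rather than homo-coupling, C–C rather than C–O coupling, one regioisomer, and no further oxidation of 3. Cross-selectivity should follow from the gap in oxidation potential (phenolate of 1 far below 2), the gap in nucleophilicity (2 far above 1) and the excess of 2, and C–C selectivity from HFIP hydrogen-bonding at the phenoxyl oxygen; the regiochemistry is fixed by the substrates, since the para position of 1 is blocked by CO2Me and its two ortho carbons are equivalent, while in 2 C4 and C6 are equivalent, C2 is shielded by two isopropoxy groups and C5 is not activated. Further oxidation of the twisted, HFIP-solvated biaryl should be limited by stopping the electrolysis at about 2 F per mol and recovering unreacted 1 and 2.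

Step 2
Reactants: 3 methyl 4-hydroxy-3-[2,4-di(propan-2-yloxy)phenyl]benzoate
Product: 4 methyl 4-methoxy-3-[2,4-di(propan-2-yloxy)phenyl]benzoate
Conditions: MeI, K2CO3, acetone, 55 °C
Reagents that add atoms: iodomethane, CI
Why: Williamson ether synthesis; the phenol para to the ester is acidic, its phenolate is the only nucleophile in 3, and SN2 methylation installs the 4‴-OMe group.

Step 3
Reactants: 4 methyl 4-methoxy-3-[2,4-di(propan-2-yloxy)phenyl]benzoate; 5 1-(2,6-dihydroxy-4-methoxyphenyl)ethan-1-one
Product: 7 5-hydroxy-7-methoxy-2-{4-methoxy-3-[2,4-di(propan-2-yloxy)phenyl]phenyl}-4H-chromen-4-one, via 1,3-diketone 6 (not isolated)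
Conditions: 5 (1.3 equiv), LiHMDS (5 equiv), THF, −78 → 0 °C; then 4, 0 °C → reflux; aq. HCl; crude 6, TsOH·H2O (cat.), toluene, 90 °C
Reagents that add atoms: none
Why: Crossed Claisen condensation of the lithium polyanion of 5 with the non-enolisable aryl ester 4, driven by deprotonation of the 1,3-diketone, then acid-catalysed cyclodehydration (Baker–Venkataraman-type flavone synthesis); the two ortho hydroxyls of 5 are equivalent, so only the 5-hydroxy-7-methoxy pattern can result, and the isopropyl ethers tolerate both the base and the mild acid.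

Step 4
Reactants: 7 5-hydroxy-7-methoxy-2-{4-methoxy-3-[2,4-di(propan-2-yloxy)phenyl]phenyl}-4H-chromen-4-one
Product: 9 2-{3-[5-acetyl-4-hydroxy-2-(propan-2-yloxy)phenyl]-4-methoxyphenyl}-5-hydroxy-7-methoxy-4H-chromen-4-one, via diisopropoxy aryl methyl ketone 8 (not isolated)
Conditions: AcCl (1.5 equiv), TiCl4 (4 equiv), CH2Cl2, −20 → 0 °C; aq. HCl work-up
Reagents that add atoms: acetyl chloride, CC(=O)Cl
Why: Friedel–Crafts acetylation at the one unhindered carbon of ring A that is para to one isopropoxy group and ortho to the other, followed in the same pot by chelation-controlled TiCl4 cleavage of the isopropyl ether ortho to the new ketone (this frees the future O1); the titanium-bound 5-hydroxychromone and ring B are deactivated, and the non-chelated isopropyl ether and all methyl ethers should survive at or below 0 °C.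

Step 5
Reactants: 9 2-{3-[5-acetyl-4-hydroxy-2-(propan-2-yloxy)phenyl]-4-methoxyphenyl}-5-hydroxy-7-methoxy-4H-chromen-4-one; 10 4-methoxybenzaldehyde
Product: 13 3-hydroxy-6-[5-(5-hydroxy-7-methoxy-4-oxo-4H-chromen-2-yl)-2-methoxyphenyl]-2-(4-methoxyphenyl)-7-(propan-2-yloxy)-4H-chromen-4-one, via (E)-chalcone 11 (not isolated), via trans-dihydroflavonol 12 (not isolated)
Conditions: 10 (1.5 equiv), KOH (50% aq.), EtOH/THF, rt; then 30% H2O2, 0 °C → rt; aq. HCl
Reagents that add atoms: hydrogen peroxide, OO
Why: Claisen–Schmidt condensation to the 2′-hydroxychalcone, then Algar–Flynn–Oyamada oxidative cyclisation; the chalcone has no 6′-substituent, the case in which the flavonol rather than the aurone is formed, the flavone unit is shielded as its 5-phenolate against hydroxide and hydroperoxide, and the two transient stereocentres of 12 vanish on dehydrogenation.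

Step 6
Reactants: 13 3-hydroxy-6-[5-(5-hydroxy-7-methoxy-4-oxo-4H-chromen-2-yl)-2-methoxyphenyl]-2-(4-methoxyphenyl)-7-(propan-2-yloxy)-4H-chromen-4-one
Product: 14 3,7-dihydroxy-6-[5-(5-hydroxy-7-methoxy-4-oxo-4H-chromen-2-yl)-2-methoxyphenyl]-2-(4-methoxyphenyl)-4H-chromen-4-one
Conditions: BCl3 (5 equiv), CH2Cl2, −78 → 0 °C; then H2O
Reagents that add atoms: none
Why: Lewis-acid dealkylation; BCl3 cleaves a secondary-alkyl aryl ether by an SN1-like path much faster than non-chelated aryl methyl ethers, so only O7 should be unmasked, and the boron chelates at the two hydroxy-ketone sites are hydrolysed on work-up.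

**Compound list**

1 | methyl 4-hydroxybenzoate | COC(=O)c1ccc(O)cc1 | starting material
2 | 1,3-di(propan-2-yloxy)benzene | CC(C)Oc1cccc(OC(C)C)c1 | starting material
3 | methyl 4-hydroxy-3-[2,4-di(propan-2-yloxy)phenyl]benzoate | COC(=O)c1ccc(O)c(-c2ccc(OC(C)C)cc2OC(C)C)c1 | intermediate
4 | methyl 4-methoxy-3-[2,4-di(propan-2-yloxy)phenyl]benzoate | COC(=O)c1ccc(OC)c(-c2ccc(OC(C)C)cc2OC(C)C)c1 | intermediate
5 | 1-(2,6-dihydroxy-4-methoxyphenyl)ethan-1-one | CC(=O)c1c(O)cc(OC)cc1O | starting material
6 | 1-(2,6-dihydroxy-4-methoxyphenyl)-3-{4-methoxy-3-[2,4-di(propan-2-yloxy)phenyl]phenyl}propane-1,3-dione | COc1cc(O)c(C(=O)CC(=O)c2ccc(OC)c(-c3ccc(OC(C)C)cc3OC(C)C)c2)c(O)c1 | intermediate (not isolated)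
7 | 5-hydroxy-7-methoxy-2-{4-methoxy-3-[2,4-di(propan-2-yloxy)phenyl]phenyl}-4H-chromen-4-one | COc1cc(O)c2c(=O)cc(-c3ccc(OC)c(-c4ccc(OC(C)C)cc4OC(C)C)c3)oc2c1 | intermediate
8 | 2-{3-[5-acetyl-2,4-di(propan-2-yloxy)phenyl]-4-methoxyphenyl}-5-hydroxy-7-methoxy-4H-chromen-4-one | COc1cc(O)c2c(=O)cc(-c3ccc(OC)c(-c4cc(C(C)=O)c(OC(C)C)cc4OC(C)C)c3)oc2c1 | intermediate (not isolated)
9 | 2-{3-[5-acetyl-4-hydroxy-2-(propan-2-yloxy)phenyl]-4-methoxyphenyl}-5-hydroxy-7-methoxy-4H-chromen-4-one | COc1cc(O)c2c(=O)cc(-c3ccc(OC)c(-c4cc(C(C)=O)c(O)cc4OC(C)C)c3)oc2c1 | intermediate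
10 | 4-methoxybenzaldehyde | COc1ccc(C=O)cc1 | starting material
11 | 5-hydroxy-2-{3-[4-hydroxy-5-[(2E)-3-(4-methoxyphenyl)prop-2-enoyl]-2-(propan-2-yloxy)phenyl]-4-methoxyphenyl}-7-methoxy-4H-chromen-4-one | COc1ccc(/C=C/C(=O)c2cc(-c3cc(-c4cc(=O)c5c(O)cc(OC)cc5o4)ccc3OC)c(OC(C)C)cc2O)cc1 | intermediate (not isolated)
12 | rac-(2R,3R)-3-hydroxy-6-[5-(5-hydroxy-7-methoxy-4-oxo-4H-chromen-2-yl)-2-methoxyphenyl]-2-(4-methoxyphenyl)-7-(propan-2-yloxy)chroman-4-one (trans, racemic; one enantiomer drawn) | COc1ccc([C@@H]2[C@@H](O)C(=O)c3cc(-c4cc(-c5cc(=O)c6c(O)cc(OC)cc6o5)ccc4OC)c(OC(C)C)cc3O2)cc1 | intermediate (not isolated)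
13 | 3-hydroxy-6-[5-(5-hydroxy-7-methoxy-4-oxo-4H-chromen-2-yl)-2-methoxyphenyl]-2-(4-methoxyphenyl)-7-(propan-2-yloxy)-4H-chromen-4-one | COc1ccc(-c2oc3cc(OC(C)C)c(-c4cc(-c5cc(=O)c6c(O)cc(OC)cc6o5)ccc4OC)cc3c(=O)c2O)cc1 | intermediate
14 | 3,7-dihydroxy-6-[5-(5-hydroxy-7-methoxy-4-oxo-4H-chromen-2-yl)-2-methoxyphenyl]-2-(4-methoxyphenyl)-4H-chromen-4-one | COc1ccc(-c2oc3cc(O)c(-c4cc(-c5cc(=O)c6c(O)cc(OC)cc6o5)ccc4OC)cc3c(=O)c2O)cc1 | target

**Count and risks**

Total step count: 6. Longest linear sequence: 6 steps (1 and 2 → 14).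

Steps most likely to fail:

1. Step 1. The ester-bearing phenoxyl radical may form too slowly, couple with itself or through oxygen, or the electron-rich product may be oxidised further (for example by cyclisation onto the neighbouring ring), so that the cross-coupled biaryl is only a minor product. The fallback sets out from 1 and 2 and returns at 3, replacing the dehydrogenative coupling by a cross-coupling of prefunctionalised simple arenes. Compound 1 is brominated ortho to the hydroxyl (NBS, MeCN, 0 °C) to methyl 3-bromo-4-hydroxybenzoate F1. Compound 2 is brominated at C4 (NBS, MeCN, 0 °C) to 1-bromo-2,4-di(propan-2-yloxy)benzene F2, which Miyaura borylation (B2pin2, Pd(dppf)Cl2, KOAc, dioxane, 90 °C) converts into 2-[2,4-di(propan-2-yloxy)phenyl]-4,4,5,5-tetramethyl-1,3,2-dioxaborolane F3. Suzuki–Miyaura coupling of F1 with F3 (Pd(OAc)2/SPhos, K3PO4, toluene/H2O, 90 °C) should give 3, and the route continues with step 2.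

2. Step 4. The Lewis acid may be sequestered by the chromone so that acylation stalls, or ether cleavage may not stay confined to the chelated isopropyl group. The fallback sets out from 7 and returns at 9, separating deprotection, acylation and re-protection. BCl3 (excess, CH2Cl2, 0 °C → rt) removes both isopropyl groups to give 2-[3-(2,4-dihydroxyphenyl)-4-methoxyphenyl]-5-hydroxy-7-methoxy-4H-chromen-4-one F4. The free resorcinol ring, now by far the most nucleophilic ring, is C-acetylated with AcOH/BF3·OEt2 (80 °C, Nencki-type) to 2-[3-(5-acetyl-2,4-dihydroxyphenyl)-4-methoxyphenyl]-5-hydroxy-7-methoxy-4H-chromen-4-one F5. The only hydroxyl that is not hydrogen-bonded to a carbonyl is then alkylated (2-bromopropane, K2CO3, DMF, 50 °C) to give 9.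

3. Step 5. During the long alkaline aldol and the peroxide treatment, hydroxide may open the chromone ring, or the oxidative cyclisation may stop at the dihydroflavonol or divert to an aurone. The fallback sets out from 9 and 10 and returns at 13, building the flavonol ring without hydroxide or peroxide. Pyrrolidine in refluxing EtOH should effect aldol condensation and oxa-Michael closure to the racemic flavanone 6-[5-(5-hydroxy-7-methoxy-4-oxo-4H-chromen-2-yl)-2-methoxyphenyl]-2-(4-methoxyphenyl)-7-(propan-2-yloxy)chroman-4-one F6. α-Nitrosation of its C3 methylene (isoamyl nitrite, HCl, THF/EtOH, 0 °C → rt) gives the 3-(hydroxyimino)chroman-4-one F7. Oxime exchange (aq. formaldehyde, HCl, 40 °C) releases the 3-oxo compound, which is the keto tautomer of 13 and enolises to it; the route continues with step 6.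

**Further compounds**

F1 | step 1 | methyl 3-bromo-4-hydroxybenzoate | COC(=O)c1ccc(O)c(Br)c1
F2 | step 1 | 1-bromo-2,4-di(propan-2-yloxy)benzene | CC(C)Oc1ccc(Br)c(OC(C)C)c1
F3 | step 1 | 2-[2,4-di(propan-2-yloxy)phenyl]-4,4,5,5-tetramethyl-1,3,2-dioxaborolane | CC(C)Oc1ccc(B2OC(C)(C)C(C)(C)O2)c(OC(C)C)c1
F4 | step 4 | 2-[3-(2,4-dihydroxyphenyl)-4-methoxyphenyl]-5-hydroxy-7-methoxy-4H-chromen-4-one | COc1cc(O)c2c(=O)cc(-c3ccc(OC)c(-c4ccc(O)cc4O)c3)oc2c1
F5 | step 4 | 2-[3-(5-acetyl-2,4-dihydroxyphenyl)-4-methoxyphenyl]-5-hydroxy-7-methoxy-4H-chromen-4-one | COc1cc(O)c2c(=O)cc(-c3ccc(OC)c(-c4cc(C(C)=O)c(O)cc4O)c3)oc2c1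
F6 | step 5 | rac-6-[5-(5-hydroxy-7-methoxy-4-oxo-4H-chromen-2-yl)-2-methoxyphenyl]-2-(4-methoxyphenyl)-7-(propan-2-yloxy)chroman-4-one | COc1ccc(C2CC(=O)c3cc(-c4cc(-c5cc(=O)c6c(O)cc(OC)cc6o5)ccc4OC)c(OC(C)C)cc3O2)cc1
F7 | step 5 | rac-3-(hydroxyimino)-6-[5-(5-hydroxy-7-methoxy-4-oxo-4H-chromen-2-yl)-2-methoxyphenyl]-2-(4-methoxyphenyl)-7-(propan-2-yloxy)chroman-4-one | COc1ccc(C2Oc3cc(OC(C)C)c(-c4cc(-c5cc(=O)c6c(O)cc(OC)cc6o5)ccc4OC)cc3C(=O)C2=NO)cc1
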